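**Strategy**

Atoms are numbered C1–C9 along the 2-methyldienoate half (C1 = carbonyl) and C1'–C9' along the other. The 20-membered diolide ring is opened at the C5–C6 single bond, where the Z,Z-diene meets the C6–C7 ethylene leading to the C8 methyl/C9 acyloxy pair. Seen as a vinyl group on C8, that ethylene is the direct product of a syn-crotylation, so one homoallylic alcohol supplies the stereocentres of both halves. The key step, a B-alkyl Suzuki–Miyaura macrocyclisation, hydroborates this vinyl group and joins the primary borane to a Z-alkenyl iodide with retention. Its precursor is an open-chain diester ending in the vinyl group and a (2Z,4Z)-5-iodo-2-methyldienoate.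

Key step: step 11

Assumption: the phosphono acids 11 and 16 are taken as purchasable reagents; aldehyde 10 is labile and is made fresh for each of steps 7 and 10.

**Route**

Step 1
Reactants: 1 3-[(tert-butyldimethylsilyl)oxy]propanal; 2 p-toluenesulfonylmethyl isocyanide (TosMIC)
Product: 3 5-{2-[(tert-butyldimethylsilyl)oxy]ethyl}-1,3-oxazole
Conditions: K2CO3, MeOH, reflux
Reagents that add atoms: none
Why: Van Leusen oxazole synthesis, in which the TosMIC anion adds to the aldehyde, the adduct closes to a 4-tosyloxazoline and loss of sulfinate gives the 5-monosubstituted oxazole; no stereocentre is involved.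

Step 2
Reactants: 3 5-{2-[(tert-butyldimethylsilyl)oxy]ethyl}-1,3-oxazole
Product: 4 2-(1,3-oxazol-5-yl)ethanol
Conditions: camphorsulfonic acid (10 mol %), MeOH, 0 °C to rt
Reagents that add atoms: none
Why: Acid-catalysed methanolysis of a primary silyl ether, which the weakly basic oxazole should tolerate.

Step 3
Reactants: 4 2-(1,3-oxazol-5-yl)ethanol
Product: 5 2-(1,3-oxazol-5-yl)acetaldehyde
Conditions: Dess–Martin periodinane, CH2Cl2, 0 °C to rt; cold Na2S2O3/NaHCO3 work-up; used at once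
Reagents that add atoms: none
Why: Dess–Martin oxidation under mild, non-basic conditions should give the enolisable heteroarylacetaldehyde without over-oxidation or self-condensation.

Step 4
Reactants: 5 2-(1,3-oxazol-5-yl)acetaldehyde
Product: 7 (2R,3R)-3-methyl-1-(1,3-oxazol-5-yl)pent-4-en-2-ol, via borinate 6 (not isolated)
Conditions: (−)-Ipc2B[(Z)-crotyl] (from cis-2-butene, n-BuLi, KOt-Bu, (−)-Ipc2BOMe, BF3·OEt2), THF, −78 °C; then NaOH, H2O2, 0 °C to rt
Reagents that add atoms: (−)-(Z)-crotyldiisopinocampheylborane, C/C=C\CB([C@H]1[C@H](C)[C@H]2C[C@@H](C1)C2(C)C)[C@H]1[C@H](C)[C@H]2C[C@@H](C1)C2(C)C, made in the flask from cis-2-butene, C/C=C\C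
Why: Brown asymmetric crotylboration through a closed chair transition state, in which the Z-crotyl geometry sets the syn C2/C3 relationship and the isopinocampheyl groups derived from (+)-α-pinene select the aldehyde face that leads to the (2R,3R) alcohol.

Step 5
Reactants: 8 ethyl (Z)-3-iodoacrylate
Product: 10 (Z)-3-iodoprop-2-enal, via aluminium hemiacetal 9 (not isolated)
Conditions: i-Bu2AlH (1.05 equiv), CH2Cl2, −78 °C; MeOH, aq. potassium sodium tartrate, cold; dried solution used at once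
Reagents that add atoms: none
Why: Partial ester reduction that stops at the tetrahedral aluminium hemiacetal at −78 °C, which releases the enal on cold work-up with the Z double bond intact.

Step 6
Reactants: 7 (2R,3R)-3-methyl-1-(1,3-oxazol-5-yl)pent-4-en-2-ol; 11 2-[bis(2,2,2-trifluoroethoxy)phosphoryl]acetic acid
Product: 12 (2R,3R)-3-methyl-1-(1,3-oxazol-5-yl)pent-4-en-2-yl 2-[bis(2,2,2-trifluoroethoxy)phosphoryl]acetate
Conditions: DCC, DMAP (5 mol %), CH2Cl2, 0 °C to rt
Reagents that add atoms: none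
Why: Steglich carbodiimide esterification of the secondary alcohol, in which the C–O bond of 7 is not broken and C2 keeps its configuration.

Step 7
Reactants: 12 (2R,3R)-3-methyl-1-(1,3-oxazol-5-yl)pent-4-en-2-yl 2-[bis(2,2,2-trifluoroethoxy)phosphoryl]acetate; 10 (Z)-3-iodoprop-2-enal
Product: 13 (2R,3R)-3-methyl-1-(1,3-oxazol-5-yl)pent-4-en-2-yl (2Z,4Z)-5-iodopenta-2,4-dienoate
Conditions: KN(SiMe3)2, 18-crown-6, THF, −78 °C; then 10, −78 °C, dark
Reagents that add atoms: none
Why: Still–Gennari variant of the Horner–Wadsworth–Emmons olefination, in which the electron-poor trifluoroethyl phosphonate under dissociating conditions eliminates fast from the kinetic adduct to give the 2Z enoate, while the 4Z iodoalkene of 10 is carried through unchanged.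

Step 8
Reactants: 7 (2R,3R)-3-methyl-1-(1,3-oxazol-5-yl)pent-4-en-2-ol; 13 (2R,3R)-3-methyl-1-(1,3-oxazol-5-yl)pent-4-en-2-yl (2Z,4Z)-5-iodopenta-2,4-dienoate
Product: 15 (2R,3R)-3-methyl-1-(1,3-oxazol-5-yl)pent-4-en-2-yl (2Z,4Z,8R,9R)-9-hydroxy-8-methyl-10-(1,3-oxazol-5-yl)deca-2,4-dienoate, via bis-boryl adduct 14 (not isolated)
Conditions: 7 (1.5 equiv), 9-BBN (2.2 equiv per 7), THF, 0 °C to rt; H2O; then 13, Pd(dppf)Cl2 (10 mol %), AsPh3, Cs2CO3, DMF/THF/H2O, rt
Reagents that add atoms: none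
Why: Intermolecular B-alkyl Suzuki–Miyaura coupling, in which 9-BBN adds anti-Markovnikov to the terminal alkene of 7 (one further equivalent is taken up by the hydroxyl), residual B–H is destroyed with water so that the vinyl group of 13 survives, and the primary borane couples with the Z-alkenyl iodide with retention of both Z double bonds.

Step 9
Reactants: 15 (2R,3R)-3-methyl-1-(1,3-oxazol-5-yl)pent-4-en-2-yl (2Z,4Z,8R,9R)-9-hydroxy-8-methyl-10-(1,3-oxazol-5-yl)deca-2,4-dienoate; 16 2-[bis(2,2,2-trifluoroethoxy)phosphoryl]propanoic acid (racemic)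
Product: 17 (2R,3R)-3-methyl-1-(1,3-oxazol-5-yl)pent-4-en-2-yl (2Z,4Z,8R,9R)-9-({2-[bis(2,2,2-trifluoroethoxy)phosphoryl]propanoyl}oxy)-8-methyl-10-(1,3-oxazol-5-yl)deca-2,4-dienoate (both epimers at the phosphonate carbon)
Conditions: DCC, DMAP (5 mol %), CH2Cl2, 0 °C
Reagents that add atoms: none
Why: Steglich esterification at low temperature, which should leave the Z,Z-dienoate untouched; the epimeric phosphonate carbon is of no consequence because it becomes sp2 in the next step.

Step 10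
Reactants: 17 (2R,3R)-3-methyl-1-(1,3-oxazol-5-yl)pent-4-en-2-yl (2Z,4Z,8R,9R)-9-({2-[bis(2,2,2-trifluoroethoxy)phosphoryl]propanoyl}oxy)-8-methyl-10-(1,3-oxazol-5-yl)deca-2,4-dienoate; 10 (Z)-3-iodoprop-2-enal
Product: 18 (2R,3R)-3-methyl-1-(1,3-oxazol-5-yl)pent-4-en-2-yl (2Z,4Z,8R,9R)-9-{[(2Z,4Z)-5-iodo-2-methylpenta-2,4-dienoyl]oxy}-8-methyl-10-(1,3-oxazol-5-yl)deca-2,4-dienoate
Conditions: KN(SiMe3)2, 18-crown-6, THF, −78 °C; then 10, −78 to −40 °C, dark
Reagents that add atoms: none
Why: Still–Gennari olefination with an α-methyl phosphonate, the standard way to a Z-configured 2-methyl enoate (angelate type), which places the ester carbonyl cis to C4 without ever handling the isomerisation-prone free acid.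

Step 11
Reactants: 18 (2R,3R)-3-methyl-1-(1,3-oxazol-5-yl)pent-4-en-2-yl (2Z,4Z,8R,9R)-9-{[(2Z,4Z)-5-iodo-2-methylpenta-2,4-dienoyl]oxy}-8-methyl-10-(1,3-oxazol-5-yl)deca-2,4-dienoate
Product: 20 (3Z,5Z,9R,10R,13Z,15Z,19R,20R)-3,9,19-trimethyl-10,20-bis(1,3-oxazol-5-ylmethyl)-1,11-dioxacycloicosa-3,5,13,15-tetraene-2,12-dione (CNP0128396.1), via alkylborane 19 (not isolated)
Conditions: 9-BBN (1.5 equiv), THF, 0 °C to rt; H2O; then slow addition to Pd(dppf)Cl2 (20 mol %), AsPh3, Cs2CO3, DMF/THF/H2O, about 1 mM, rt to 40 °C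
Reagents that add atoms: none
Why: 9-BBN adds anti-Markovnikov to the only monosubstituted alkene of 18, and after water and Cs2CO3 are added the primary alkylborate transmetalates to the alkenylpalladium iodide formed by oxidative addition at the Z C5–I bond; reductive elimination then forms the C5–C6 sp2–sp3 bond. The closest known reaction type is the macrocyclising B-alkyl Suzuki–Miyaura coupling of an ω-alkenyl alkenyl iodide. The 20-membered ring closes in the endo sense, both reacting carbons becoming ring members, through reductive elimination from a large-ring alkyl(alkenyl)palladium intermediate, which slow addition at high dilution favours over oligomerisation. No stereocentre is formed: C8, C9, C8' and C9' are spectators, and the 4Z geometry is kept because oxidative addition and reductive elimination are stereoretentive at the alkenyl carbon. The step needs chemoselective hydroboration and a coupling faster than protodeboronation; the first rests on the strong preference of 9-BBN for a terminal alkene over the iodoalkene and the electron-poor dienoates, the second on the unhindered primary borane and the AsPh3-assisted transmetalation.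

**Compound list**

1 | 3-[(tert-butyldimethylsilyl)oxy]propanal | O=CCCO[Si](C)(C)C(C)(C)C | starting material
2 | p-toluenesulfonylmethyl isocyanide (TosMIC) | Cc1ccc(cc1)S(=O)(=O)C[N+]#[C-] | starting material
3 | 5-{2-[(tert-butyldimethylsilyl)oxy]ethyl}-1,3-oxazole | CC(C)(C)[Si](C)(C)OCCc1cnco1 | intermediate
4 | 2-(1,3-oxazol-5-yl)ethanol | OCCc1cnco1 | intermediate
5 | 2-(1,3-oxazol-5-yl)acetaldehyde | O=CCc1cnco1 | intermediate
6 | (2R,3R)-3-methyl-1-(1,3-oxazol-5-yl)pent-4-en-2-yl diisopinocampheylborinate | C=C[C@@H](C)[C@@H](Cc1cnco1)OB([C@H]1[C@H](C)[C@H]2C[C@@H](C1)C2(C)C)[C@H]1[C@H](C)[C@H]2C[C@@H](C1)C2(C)C | intermediate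
7 | (2R,3R)-3-methyl-1-(1,3-oxazol-5-yl)pent-4-en-2-ol | C=C[C@@H](C)[C@@H](Cc1cnco1)O | intermediate
8 | ethyl (Z)-3-iodoacrylate | CCOC(=O)/C=C\I | starting material
9 | diisobutylaluminium hemiacetal of 8, [(Z)-1-ethoxy-3-iodoprop-2-en-1-yl]oxy-diisobutylalane | CCOC(O[Al](CC(C)C)CC(C)C)/C=C\I | intermediate
10 | (Z)-3-iodoprop-2-enal | O=C/C=C\I | intermediate
11 | 2-[bis(2,2,2-trifluoroethoxy)phosphoryl]acetic acid | OC(=O)CP(=O)(OCC(F)(F)F)OCC(F)(F)F | starting material
12 | (2R,3R)-3-methyl-1-(1,3-oxazol-5-yl)pent-4-en-2-yl 2-[bis(2,2,2-trifluoroethoxy)phosphoryl]acetate | C=C[C@@H](C)[C@@H](Cc1cnco1)OC(=O)CP(=O)(OCC(F)(F)F)OCC(F)(F)F | intermediate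
13 | (2R,3R)-3-methyl-1-(1,3-oxazol-5-yl)pent-4-en-2-yl (2Z,4Z)-5-iodopenta-2,4-dienoate | C=C[C@@H](C)[C@@H](Cc1cnco1)OC(=O)/C=C\C=C/I | intermediate
14 | 9-[(3R,4R)-4-(9-borabicyclo[3.3.1]nonan-9-yloxy)-3-methyl-5-(1,3-oxazol-5-yl)pentyl]-9-borabicyclo[3.3.1]nonane | C1CCC2CCCC1B2CC[C@@H](C)[C@@H](Cc1cnco1)OB1C2CCCC1CCC2 | intermediate
15 | (2R,3R)-3-methyl-1-(1,3-oxazol-5-yl)pent-4-en-2-yl (2Z,4Z,8R,9R)-9-hydroxy-8-methyl-10-(1,3-oxazol-5-yl)deca-2,4-dienoate | C=C[C@@H](C)[C@@H](Cc1cnco1)OC(=O)/C=C\C=C/CC[C@@H](C)[C@@H](Cc1cnco1)O | intermediate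
16 | 2-[bis(2,2,2-trifluoroethoxy)phosphoryl]propanoic acid (racemic) | CC(C(=O)O)P(=O)(OCC(F)(F)F)OCC(F)(F)F | starting material
17 | (2R,3R)-3-methyl-1-(1,3-oxazol-5-yl)pent-4-en-2-yl (2Z,4Z,8R,9R)-9-({2-[bis(2,2,2-trifluoroethoxy)phosphoryl]propanoyl}oxy)-8-methyl-10-(1,3-oxazol-5-yl)deca-2,4-dienoate (both epimers at the phosphonate carbon) | C=C[C@@H](C)[C@@H](Cc1cnco1)OC(=O)/C=C\C=C/CC[C@@H](C)[C@@H](Cc1cnco1)OC(=O)C(C)P(=O)(OCC(F)(F)F)OCC(F)(F)F | intermediate
18 | (2R,3R)-3-methyl-1-(1,3-oxazol-5-yl)pent-4-en-2-yl (2Z,4Z,8R,9R)-9-{[(2Z,4Z)-5-iodo-2-methylpenta-2,4-dienoyl]oxy}-8-methyl-10-(1,3-oxazol-5-yl)deca-2,4-dienoate | C=C[C@@H](C)[C@@H](Cc1cnco1)OC(=O)/C=C\C=C/CC[C@@H](C)[C@@H](Cc1cnco1)OC(=O)/C(C)=C\C=C/I | intermediate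
19 | B-alkyl-9-BBN of 18 (terminal CH=CH2 turned into CH2CH2–B(C8H14), all else unchanged) | C1CCC2CCCC1B2CC[C@@H](C)[C@@H](Cc1cnco1)OC(=O)/C=C\C=C/CC[C@@H](C)[C@@H](Cc1cnco1)OC(=O)/C(C)=C\C=C/I | intermediate
20 | (3Z,5Z,9R,10R,13Z,15Z,19R,20R)-3,9,19-trimethyl-10,20-bis(1,3-oxazol-5-ylmethyl)-1,11-dioxacycloicosa-3,5,13,15-tetraene-2,12-dione | C/C1=C/C=C\CC[C@@H](C)[C@@H](Cc2cnco2)OC(=O)/C=C\C=C/CC[C@@H](C)[C@@H](Cc2cnco2)OC1=O | target

**Count and risks**

Total step count: 11 (step 5 is run twice, once for each olefination).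
Longest linear sequence: 10 steps (steps 1–4 and 6–11, from compound 1).

Steps most likely to fail:

Step 11. At high dilution the alkylborane may be lost by protodeboronation or β-hydride elimination before it meets the alkenylpalladium intermediate, or hydroboration may spill over onto the dienoates, so that reduced open-chain material and oligomers form instead of the ring. The fallback sets out from 18 and closes the same C5–C6 bond with zinc instead of boron, under base-free anhydrous conditions. The 9-BBN adduct 19 is oxidised with NaBO3·4H2O to the primary alcohol F1, which can be purified. I2, PPh3 and imidazole convert it into the primary iodide F2. Activated zinc dust with LiCl in THF inserts selectively into the sp3 C–I bond to give the alkylzinc iodide F3. Slow addition of F3 to Pd(PPh3)4 in THF/DMA brings about an intramolecular Negishi coupling that returns to 20.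

Step 10. Aldehyde 10 may isomerise from Z to E while it is handled, or the α-methyl phosphonate anion of the complex ester 17 may react with eroded Z-selectivity, giving geometric isomers of 18 that cannot be separated at this stage. The fallback sets out from 15 and builds the iododienoic acid separately from an alkyne, so that 10 is not needed. Purchasable ethyl 2-[bis(2,2,2-trifluoroethoxy)phosphoryl]propanoate and 3-(trimethylsilyl)propynal are joined by a Still–Gennari olefination to the silyl enynoate F4. N-Iodosuccinimide with catalytic AgNO3 turns it into the iodoalkyne F5. Diimide, from 2-nitrobenzenesulfonyl hydrazide and Et3N, reduces the iodoalkyne cis to the Z,Z-iododienoate F6, and LiOH in THF/H2O gives the acid F7. Its mixed anhydride with 2,4,6-trichlorobenzoyl chloride (Et3N, toluene, no DMAP, to avoid addition–elimination isomerisation) acylates 15 and returns to 18.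

Step 4. Aldehyde 5 may enolise or self-condense in the basic reagent mixture, with loss of material and of enantio- and diastereoselectivity. The fallback sets out from 1 and runs the crotylation on this robust aldehyde, building the oxazole afterwards. The same (−)-(Z)-crotyldiisopinocampheylborane adds to 1 to give the borinate F8, and oxidative work-up frees the syn homoallylic alcohol F9. TBSOTf and 2,6-lutidine give the bis-silyl ether F10. HF·pyridine in pyridine/THF at 0 °C removes only the primary silyl group to give the primary alcohol F11. Dess–Martin oxidation gives the β-silyloxy aldehyde F12. TosMIC 2 with K2CO3 in MeOH gives the silyl-protected oxazole F13, and Bu4NF returns to 7.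

Further compounds
F1 | step 11 | (2R,3R)-5-hydroxy-3-methyl-1-(1,3-oxazol-5-yl)pentan-2-yl (2Z,4Z,8R,9R)-9-{[(2Z,4Z)-5-iodo-2-methylpenta-2,4-dienoyl]oxy}-8-methyl-10-(1,3-oxazol-5-yl)deca-2,4-dienoate | OCC[C@@H](C)[C@@H](Cc1cnco1)OC(=O)/C=C\C=C/CC[C@@H](C)[C@@H](Cc1cnco1)OC(=O)/C(C)=C\C=C/I
F2 | step 11 | (2R,3R)-5-iodo-3-methyl-1-(1,3-oxazol-5-yl)pentan-2-yl (2Z,4Z,8R,9R)-9-{[(2Z,4Z)-5-iodo-2-methylpenta-2,4-dienoyl]oxy}-8-methyl-10-(1,3-oxazol-5-yl)deca-2,4-dienoate | ICC[C@@H](C)[C@@H](Cc1cnco1)OC(=O)/C=C\C=C/CC[C@@H](C)[C@@H](Cc1cnco1)OC(=O)/C(C)=C\C=C/I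
F3 | step 11 | alkylzinc iodide of F2 (primary C–I turned into C–ZnI) | I[Zn]CC[C@@H](C)[C@@H](Cc1cnco1)OC(=O)/C=C\C=C/CC[C@@H](C)[C@@H](Cc1cnco1)OC(=O)/C(C)=C\C=C/I
F4 | step 10 | ethyl (Z)-2-methyl-5-(trimethylsilyl)pent-2-en-4-ynoate | CCOC(=O)/C(C)=C\C#C[Si](C)(C)C
F5 | step 10 | ethyl (Z)-5-iodo-2-methylpent-2-en-4-ynoate | CCOC(=O)/C(C)=C\C#CI
F6 | step 10 | ethyl (2Z,4Z)-5-iodo-2-methylpenta-2,4-dienoate | CCOC(=O)/C(C)=C\C=C/I
F7 | step 10 | (2Z,4Z)-5-iodo-2-methylpenta-2,4-dienoic acid | OC(=O)/C(C)=C\C=C/I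
F8 | step 4 | (3R,4R)-1-[(tert-butyldimethylsilyl)oxy]-4-methylhex-5-en-3-yl diisopinocampheylborinate | C=C[C@@H](C)[C@@H](CCO[Si](C)(C)C(C)(C)C)OB([C@H]1[C@H](C)[C@H]2C[C@@H](C1)C2(C)C)[C@H]1[C@H](C)[C@H]2C[C@@H](C1)C2(C)C
F9 | step 4 | (3R,4R)-1-[(tert-butyldimethylsilyl)oxy]-4-methylhex-5-en-3-ol | C=C[C@@H](C)[C@@H](CCO[Si](C)(C)C(C)(C)C)O
F10 | step 4 | (3R,4R)-1,3-bis[(tert-butyldimethylsilyl)oxy]-4-methylhex-5-ene | C=C[C@@H](C)[C@@H](CCO[Si](C)(C)C(C)(C)C)O[Si](C)(C)C(C)(C)C
F11 | step 4 | (3R,4R)-3-[(tert-butyldimethylsilyl)oxy]-4-methylhex-5-en-1-ol | C=C[C@@H](C)[C@@H](CCO)O[Si](C)(C)C(C)(C)C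
F12 | step 4 | (3R,4R)-3-[(tert-butyldimethylsilyl)oxy]-4-methylhex-5-enal | C=C[C@@H](C)[C@@H](CC=O)O[Si](C)(C)C(C)(C)C
F13 | step 4 | 5-{(2R,3R)-2-[(tert-butyldimethylsilyl)oxy]-3-methylpent-4-en-1-yl}-1,3-oxazole | C=C[C@@H](C)[C@@H](Cc1cnco1)O[Si](C)(C)C(C)(C)C
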